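**Ass­umption:** moracin Q has no stereocentres (the SMILES is achiral), so the compound is made as drawn; no step creates a stereocentre.

## Retrosynthetic overview

1. Moracin Q ⇐ tris-MOM ether by one global acidic deprotection.
2. The furan ring (the only ring formed; both benzene rings are bought) ⇐ late Sonogashira coupling/5-endo-dig cyclisation of a pentasubstituted o-iodophenol (core, with ketone) and 3,5-bis(MOMO)phenylacetylene.
3. Iodophenol ⇐ ortho-iodination ⇐ Ir C–H borylation/oxidation (OH placed para to OMe by sterics) ⇐ Pd α-arylation of 3-methylbutan-2-one with 1-bromo-2-methoxy-3-(MOMO)benzene.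
4. That bromide ⇐ 2-bromophenol by ortho-formylation, O-methylation, Dakin-type oxidation and MOM protection.
5. Alkyne ⇐ resorcinol by MOM protection, meta-selective Ir borylation, Cu iododeboronation, Sonogashira with TMS-acetylene, desilylation.

## Core fragment

**Step 1**
Reactants: 1, 2-bromophenol
Product: 2, 3-bromo-2-hydroxybenzaldehyde
Conditions: MgCl2, Et3N, (CH2O)n, THF, reflux
Reagents that add atoms: paraformaldehyde (formaldehyde), C=O
Why: Mg-phenoxide-directed ortho-formylation (Casnati–Skattebøl) can only go to the one free ortho position.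

**Step 2**
Reactants: 2, 3-bromo-2-hydroxybenzaldehyde
Product: 3, 3-bromo-2-methoxybenzaldehyde
Conditions: MeI, K2CO3, DMF, rt
Reagents that add atoms: iodomethane, CI
Why: Williamson O-methylation of the only acidic OH; this methyl is the methoxy group of the target.

**Step 3**
Reactants: 3, 3-bromo-2-methoxybenzaldehyde
Product: 4, 3-bromo-2-methoxyphenol
Conditions: mCPBA, CH2Cl2, rt; then K2CO3, MeOH, rt
Reagents that add atoms: mCPBA, OOC(=O)c1cccc(Cl)c1 (delivers one O; the formyl carbon leaves as formate)
Why: Baeyer–Villiger (Dakin-type) oxidation, where the o-methoxyaryl group migrates in preference to H, gives the aryl formate, which is methanolysed to the phenol.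

**Step 4**
Reactants: 4, 3-bromo-2-methoxyphenol
Product: 5, 1-bromo-2-methoxy-3-(methoxymethoxy)benzene
Conditions: MOMCl, iPr2NEt, CH2Cl2, 0 °C → rt
Reagents that add atoms: chloromethyl methyl ether, COCCl
Why: Acetal protection of the phenol; MOM survives base, Pd, Ir, peroxide and NIS and is removed only in the last step.

**Step 5**
Reactants: 5, 1-bromo-2-methoxy-3-(methoxymethoxy)benzene; 6, 3-methylbutan-2-one (2.5 equiv)
Product: 7, 1-[2-methoxy-3-(methoxymethoxy)phenyl]-3-methylbutan-2-one
Conditions: Pd2(dba)3 (1.5 mol %), Xantphos (3.6 mol %), NaOtBu, THF, 70 °C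
Reagents that add atoms: none (all new atoms come from 6)
Why: Buchwald–Hartwig ketone α-arylation occurs at the less hindered methyl side of 6, and the ortho-substituted aryl group plus excess ketone suppress diarylation.

**Step 6**
Reactants: 7, 1-[2-methoxy-3-(methoxymethoxy)phenyl]-3-methylbutan-2-one
Product: 8, 1-[2-methoxy-3-(methoxymethoxy)-5-(4,4,5,5-tetramethyl-1,3,2-dioxaborolan-2-yl)phenyl]-3-methylbutan-2-one
Conditions: [Ir(OMe)(cod)]2 (1.5 mol %), dtbpy (3 mol %), B2pin2, THF, 80 °C
Reagents that add atoms: bis(pinacolato)diboron, CC1(C)OB(OC1(C)C)B1OC(C)(C)C(C)(C)O1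
Why: Sterically controlled Ir-catalysed C–H borylation of a 1,2,3-trisubstituted arene goes to the only C–H with no ortho neighbour, which is para to OMe.

**Step 7**
Reactants: 8, the arylboronate
Product: 9, 1-[5-hydroxy-2-methoxy-3-(methoxymethoxy)phenyl]-3-methylbutan-2-one
Conditions: 30% H2O2, aq NaOH, THF, 0 °C
Reagents that add atoms: hydrogen peroxide, OO
Why: Oxidative C–B to C–O conversion (boronate 1,2-aryl shift) is faster than any ketone oxidation at 0 °C and gives the future furan oxygen.

**Step 8**
Reactants: 9, the phenol
Product: 10, 1-[3-hydroxy-2-iodo-6-methoxy-5-(methoxymethoxy)phenyl]-3-methylbutan-2-one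
Conditions: NIS (1.0 equiv), MeCN, 0 °C, dark
Reagents that add atoms: N-iodosuccinimide, O=C1CCC(=O)N1I
Why: Electrophilic aromatic iodination goes ortho to OH and para to OMOM (para to OH is blocked by OMe), as 5-alkylresorcinol ethers halogenate next to the alkyl group and not between the oxygens.

## Alkyne fragment

**Step 9**
Reactants: 11, resorcinol
Product: 12, 1,3-bis(methoxymethoxy)benzene
Conditions: MOMCl (2.5 equiv), iPr2NEt, CH2Cl2, 0 °C → rt
Reagents that add atoms: chloromethyl methyl ether, COCCl (two equivalents incorporated)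
Why: Double acetal protection with the same group used on the core, so one final step removes all three.

**Step 10**
Reactants: 12, 1,3-bis(methoxymethoxy)benzene
Product: 13, 2-[3,5-bis(methoxymethoxy)phenyl]-4,4,5,5-tetramethyl-1,3,2-dioxaborolane
Conditions: [Ir(OMe)(cod)]2 (1 mol %), dtbpy (2 mol %), B2pin2, THF, 80 °C
Reagents that add atoms: bis(pinacolato)diboron, CC1(C)OB(OC1(C)C)B1OC(C)(C)C(C)(C)O1
Why: Ir-catalysed C–H borylation of a 1,3-disubstituted arene is sterically directed to the mutually meta 5-position.

**Step 11**
Reactants: 13, the arylboronate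
Product: 14, 1-iodo-3,5-bis(methoxymethoxy)benzene
Conditions: CuI (10 mol %), 1,10-phenanthroline (20 mol %), KI, MeOH/H2O 4:1, air, 80 °C
Reagents that add atoms: potassium iodide, [K+].[I-]
Why: Cu-mediated ipso-iododeboronation proceeds by transmetalation, so it avoids electrophilic attack on the activated ring C–H positions and is non-acidic for the MOM groups.

**Step 12**
Reactants: 14, 1-iodo-3,5-bis(methoxymethoxy)benzene; 15, ethynyltrimethylsilane
Product: 16, {[3,5-bis(methoxymethoxy)phenyl]ethynyl}trimethylsilane
Conditions: PdCl2(PPh3)2 (2 mol %), CuI (4 mol %), Et3N, THF, rt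
Reagents that add atoms: none (all new atoms come from 15)
Why: Sonogashira coupling of an unhindered aryl iodide at room temperature, with TMS preventing double coupling.

**Step 13**
Reactants: 16, the TMS-alkyne
Product: 17, 1-ethynyl-3,5-bis(methoxymethoxy)benzene
Conditions: K2CO3, MeOH, rt
Reagents that add atoms: none
Why: Methanolysis of the alkynyl C–Si bond under mild base leaves the MOM ethers untouched.

## Fragment union and completion

**Step 14**
Reactants: 10, the iodophenol; 17, 1-ethynyl-3,5-bis(methoxymethoxy)benzene (1.3 equiv)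
Product: 18, 1-{2-[3,5-bis(methoxymethoxy)phenyl]-5-methoxy-6-(methoxymethoxy)-1-benzofuran-4-yl}-3-methylbutan-2-one
Conditions: PdCl2(PPh3)2 (5 mol %), CuI (10 mol %), Et3N/DMF, 70 °C, degassed
Reagents that add atoms: none
Why: Sonogashira coupling followed in situ by Cu/Pd-promoted 5-endo-dig attack of the ortho phenoxide on the alkyne gives the 2-arylbenzofuran, and the phenoxide outcompetes the ketone enol as the nucleophile.

**Step 15**
Reactants: 18, the tris-MOM benzofuran
Product: 19, moracin Q, 1-[2-(3,5-dihydroxyphenyl)-6-hydroxy-5-methoxy-1-benzofuran-4-yl]-3-methylbutan-2-one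
Conditions: 3 M aq HCl, MeOH, 50 °C
Reagents that add atoms: none
Why: Acid-catalysed acetal hydrolysis removes the three MOM groups while the aryl methyl ether, benzofuran and ketone are stable, with methanol trapping the released formaldehyde.

## Compound list

1 | 2-bromophenol | Oc1ccccc1Br | starting material
2 | 3-bromo-2-hydroxybenzaldehyde | O=Cc1cccc(Br)c1O | intermediate
3 | 3-bromo-2-methoxybenzaldehyde | COc1c(Br)cccc1C=O | intermediate
4 | 3-bromo-2-methoxyphenol | COc1c(O)cccc1Br | intermediate
5 | 1-bromo-2-methoxy-3-(methoxymethoxy)benzene | COCOc1cccc(Br)c1OC | intermediate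
6 | 3-methylbutan-2-one | CC(=O)C(C)C | starting material
7 | 1-[2-methoxy-3-(methoxymethoxy)phenyl]-3-methylbutan-2-one | COCOc1cccc(CC(=O)C(C)C)c1OC | intermediate
8 | 1-[2-methoxy-3-(methoxymethoxy)-5-(pinacolboryl)phenyl]-3-methylbutan-2-one | COCOc1cc(B2OC(C)(C)C(C)(C)O2)cc(CC(=O)C(C)C)c1OC | intermediate
9 | 1-[5-hydroxy-2-methoxy-3-(methoxymethoxy)phenyl]-3-methylbutan-2-one | COCOc1cc(O)cc(CC(=O)C(C)C)c1OC | intermediate
10 | 1-[3-hydroxy-2-iodo-6-methoxy-5-(methoxymethoxy)phenyl]-3-methylbutan-2-one | COCOc1cc(O)c(I)c(CC(=O)C(C)C)c1OC | intermediate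
11 | resorcinol (benzene-1,3-diol) | Oc1cccc(O)c1 | starting material
12 | 1,3-bis(methoxymethoxy)benzene | COCOc1cccc(OCOC)c1 | intermediate
13 | 2-[3,5-bis(methoxymethoxy)phenyl]-4,4,5,5-tetramethyl-1,3,2-dioxaborolane | COCOc1cc(OCOC)cc(B2OC(C)(C)C(C)(C)O2)c1 | intermediate
14 | 1-iodo-3,5-bis(methoxymethoxy)benzene | COCOc1cc(I)cc(OCOC)c1 | intermediate
15 | ethynyltrimethylsilane | C#C[Si](C)(C)C | starting material
16 | {[3,5-bis(methoxymethoxy)phenyl]ethynyl}trimethylsilane | COCOc1cc(OCOC)cc(C#C[Si](C)(C)C)c1 | intermediate
17 | 1-ethynyl-3,5-bis(methoxymethoxy)benzene | COCOc1cc(OCOC)cc(C#C)c1 | intermediate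
18 | 1-{2-[3,5-bis(methoxymethoxy)phenyl]-5-methoxy-6-(methoxymethoxy)-1-benzofuran-4-yl}-3-methylbutan-2-one | COCOc1cc2oc(-c3cc(OCOC)cc(OCOC)c3)cc2c(CC(=O)C(C)C)c1OC | intermediate
19 | moracin Q | COc1c(O)cc2oc(-c3cc(O)cc(O)c3)cc2c1CC(=O)C(C)C | target

## Summary

**Total step count:** 15 (core steps 1–8, alkyne steps 9–13, union and deprotection steps 14–15).

**Longest linear sequence:** 10 steps (1 → 8, then 14 and 15, from 2-bromophenol), which is 10 of 15. The resorcinol arm is 7 steps to the target.

**Steps most likely to fail, with fallbacks**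

1. **Step 14 (Sonogashira/cyclisation).** The iodide is electron-rich and flanked on both sides, the free phenoxide can slow coupling, and alkyne homocoupling competes. Fallback: separate the two events by acetylating 10, running the Sonogashira on the aryl acetate to isolate the diarylalkyne, then closing the furan in a distinct deacetylation/5-endo-dig step (Cs2CO3/MeOH or a gold catalyst).

2. **Step 6 (Ir borylation with a free enolisable ketone).** Carbonyl reduction or enol borylation could erode yield here, and the ketone also rides through steps 7, 8 and 14. Fallback: carry the side chain as a protected alcohol. Br/Mg exchange on 5 and CuI-catalysed opening of 2-isopropyloxirane gives ArCH2CH(OH)iPr, which is TBS-protected and taken through borylation, oxidation, iodination and annulation. The ketone is then revealed (TBAF, then Dess–Martin) before MOM removal.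

3. **Step 8 (site of iodination).** Attack between the two oxygens instead of next to the side chain would give the wrong benzofuran isomer. Fallback: change the protecting-group design so sterics decide, using a bulky TIPS ether in place of MOM on the oxygen next to OMe (installed at step 4) to shield the inter-oxygen position, with fluoride removal added at the end.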